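The synthesis rests on cutting the C4–C4a bond of the pyranone (ring B). This unfolds the coumarin into an aryl propiolate: a benzene ring (ring A) that already carries the C7 methoxy group, the finished (R)-configured C8 side chain and a propiolate ester on the future O1. One palladium-catalysed hydroarylation then forms C4–C4a, closes ring B and gives the natural product with no further step. The step exploits two features. C4a is the only hydrogen-bearing carbon next to C8a, since C8 holds the acyl group, and it lies para to the C7 methoxy donor, so only one ring closure is possible. The C2' stereocentre is bought as (R)-2-hydroxy-3-methylbutanoic acid and never disturbed.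

Key step: step 9

Remark: coumarin locants (O1, C2 to C8a) are also used for the open precursors. C1' is the ketone carbon and C2' the stereocentre, which is R in the target (O > C1' > isopropyl > H) and has the same spatial arrangement as the R hydroxy acid, so no bond to C2' may be broken at any step.

Step 1
Reactants: 1 3-methoxyphenol
Product: 2 1-methoxy-3-(methoxymethoxy)benzene
Conditions: MOMCl, i-Pr2NEt, CH2Cl2, 0 °C → rt
Reagents that add atoms: chloromethyl methyl ether (MOMCl), COCCl
Why: Williamson-type O-alkylation of the phenol with an α-chloro ether gives an acetal that withstands n-BuLi, coordinates lithium for the later metalation and is removed by protic acid alone.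

Step 2
Reactants: 3 (R)-2-hydroxy-3-methylbutanoic acid
Product: 4 (R)-2-hydroxy-N-methoxy-N,3-dimethylbutanamide
Conditions: MeNH(OMe)·HCl, EDC·HCl, HOBt, N-methylmorpholine, CH2Cl2, 0 °C → rt
Reagents that add atoms: N,O-dimethylhydroxylamine hydrochloride, CNOC.Cl
Why: Carbodiimide/HOBt amide coupling (Weinreb amide formation), in which the amine outcompetes the hindered secondary hydroxyl and the configuration is kept because no bond to the stereocentre is touched.

Step 3
Reactants: 4 (R)-2-hydroxy-N-methoxy-N,3-dimethylbutanamide
Product: 5 (R)-2-(tert-butyldimethylsilyloxy)-N-methoxy-N,3-dimethylbutanamide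
Conditions: TBSCl, imidazole, DMF, rt
Reagents that add atoms: tert-butyldimethylsilyl chloride (TBSCl), CC(C)(C)[Si](C)(C)Cl
Why: Imidazole-promoted silylation of a secondary alcohol removes the acidic OH before the organolithium step and reacts only at oxygen, so the R centre is retained.

Step 4
Reactants: 2 1-methoxy-3-(methoxymethoxy)benzene, 5 (R)-2-(tert-butyldimethylsilyloxy)-N-methoxy-N,3-dimethylbutanamide
Product: 8 (R)-2-(tert-butyldimethylsilyloxy)-1-[2-methoxy-6-(methoxymethoxy)phenyl]-3-methylbutan-1-one, via aryllithium 6 (not isolated), via tetrahedral lithium adduct 7 (not isolated)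
Conditions: n-BuLi, THF, 0 °C; then 5, −78 → −20 °C; AcOH, −78 °C
Reagents that add atoms: none
Why: Directed ortho-metalation followed by Weinreb ketone synthesis: the C–H between the two oxygen substituents is the most acidic and doubly coordinated site, and chelated adduct 7 resists a second addition and keeps the α-carbon from enolising until the cold acidic quench releases the ketone.

Step 5
Reactants: 8 (R)-2-(tert-butyldimethylsilyloxy)-1-[2-methoxy-6-(methoxymethoxy)phenyl]-3-methylbutan-1-one
Product: 9 (R)-2-hydroxy-1-[2-methoxy-6-(methoxymethoxy)phenyl]-3-methylbutan-1-one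
Conditions: HF·pyridine, pyridine, THF, 0 °C → rt
Reagents that add atoms: none
Why: Fluoride-driven desilylation in a buffered, weakly acidic medium leaves the aryl MOM acetal intact and avoids the basic conditions under which an α-hydroxy ketone could epimerise or undergo an α-ketol shift.

Step 6
Reactants: 9 (R)-2-hydroxy-1-[2-methoxy-6-(methoxymethoxy)phenyl]-3-methylbutan-1-one, 10 3-methylbut-2-enoyl chloride (senecioyl chloride)
Product: 11 (R)-1-[2-methoxy-6-(methoxymethoxy)phenyl]-3-methyl-1-oxobutan-2-yl 3-methylbut-2-enoate
Conditions: pyridine, DMAP (cat.), CH2Cl2, 0 °C → rt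
Reagents that add atoms: 3-methylbut-2-enoyl chloride 10, CC(C)=CC(=O)Cl
Why: DMAP-catalysed O-acylation with an acid chloride, in which pyridine replaces a trialkylamine because it is too weak a base to form the vinylketene that would shift the double bond out of conjugation, and the C2'–O bond stays intact so R is retained.

Step 7
Reactants: 11 (R)-1-[2-methoxy-6-(methoxymethoxy)phenyl]-3-methyl-1-oxobutan-2-yl 3-methylbut-2-enoate
Product: 12 (R)-1-(2-hydroxy-6-methoxyphenyl)-3-methyl-1-oxobutan-2-yl 3-methylbut-2-enoate
Conditions: 2 M aq. HCl, THF, 40 °C
Reagents that add atoms: none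
Why: Acid-catalysed acetal hydrolysis, eased by the ortho carbonyl group, frees the phenol under conditions that spare the hindered conjugated ester and the stereocentre, whereas a Lewis acid such as BCl3 would also cleave the methyl ether ortho to the ketone.

Step 8
Reactants: 12 (R)-1-(2-hydroxy-6-methoxyphenyl)-3-methyl-1-oxobutan-2-yl 3-methylbut-2-enoate, 13 propiolic acid
Product: 14 3-methoxy-2-[(R)-3-methyl-2-(3-methylbut-2-enoyloxy)butanoyl]phenyl prop-2-ynoate
Conditions: DCC, DMAP (5 mol %), CH2Cl2, −20 → 0 °C
Reagents that add atoms: propiolic acid 13, C#CC(=O)O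
Why: Steglich esterification, the standard entry to aryl propiolates, run cold and with little DMAP so that O-acylation outruns conjugate addition to the alkyne, in an essentially neutral medium that cannot enolise the α-acyloxy ketone.

Step 9
Reactants: 14 3-methoxy-2-[(R)-3-methyl-2-(3-methylbut-2-enoyloxy)butanoyl]phenyl prop-2-ynoate
Product: 15 (R)-1-(7-methoxy-2-oxo-2H-chromen-8-yl)-3-methyl-1-oxobutan-2-yl 3-methylbut-2-enoate (target CNP0295407.1)
Conditions: Pd(OAc)2 (5 mol %), TFA/CH2Cl2 (4:1), rt
Reagents that add atoms: none
Why: In TFA, Pd(OAc)2 becomes a strongly electrophilic divalent palladium trifluoroacetate that binds the alkyne; ring A then attacks the terminal alkyne carbon through its one free carbon ortho to the ester oxygen (the future C4a) on the side away from the metal, the arenium ion loses its proton, and TFA cleaves the C3–Pd bond to leave the C3=C4 double bond and return the catalyst. The closest known reaction type is the Fujiwara intramolecular hydroarylation of aryl alkynoates, established for simple aryl propiolates such as the 3-methoxyphenyl ester, so this is a known reaction on a more heavily substituted arene. Ring B closes in the 6-endo-dig mode. No stereocentre is formed, and C2' is a spectator that the base-free medium at room temperature should leave alone, since the ketone is hindered, twisted out of the ring plane and made less basic by the acyloxy group. The step needs regioselectivity (C4a rather than C8 or ipso attack at C8a) and chemoselectivity (alkyne rather than senecioate alkene). C8 is blocked by the acyl group, C4a is para to the C7 methoxy donor and only meta to the ketone, the methoxy group is meta to C8a and so gives ipso attack no help, and the electron-poor trisubstituted senecioate alkene is a poor ligand for the electrophilic metal.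

Compound list
1 | 3-methoxyphenol | COc1cccc(O)c1 | starting material
2 | 1-methoxy-3-(methoxymethoxy)benzene | COCOc1cccc(OC)c1 | intermediate
3 | (R)-2-hydroxy-3-methylbutanoic acid | CC(C)[C@@H](O)C(=O)O | starting material
4 | (R)-2-hydroxy-N-methoxy-N,3-dimethylbutanamide | CC(C)[C@@H](O)C(=O)N(C)OC | intermediate
5 | (R)-2-(tert-butyldimethylsilyloxy)-N-methoxy-N,3-dimethylbutanamide | CC(C)[C@@H](O[Si](C)(C)C(C)(C)C)C(=O)N(C)OC | intermediate
6 | [2-methoxy-6-(methoxymethoxy)phenyl]lithium (formed in the flask) | COCOc1cccc(OC)c1[Li] | intermediate
7 | lithium (2R)-2-(tert-butyldimethylsilyloxy)-1-[methoxy(methyl)amino]-1-[2-methoxy-6-(methoxymethoxy)phenyl]-3-methylbutan-1-olate (formed in the flask, C1 undefined) | COCOc1cccc(OC)c1C([O-])(N(C)OC)[C@H](O[Si](C)(C)C(C)(C)C)C(C)C.[Li+] | intermediate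
8 | (R)-2-(tert-butyldimethylsilyloxy)-1-[2-methoxy-6-(methoxymethoxy)phenyl]-3-methylbutan-1-one | COCOc1cccc(OC)c1C(=O)[C@H](O[Si](C)(C)C(C)(C)C)C(C)C | intermediate
9 | (R)-2-hydroxy-1-[2-methoxy-6-(methoxymethoxy)phenyl]-3-methylbutan-1-one | COCOc1cccc(OC)c1C(=O)[C@H](O)C(C)C | intermediate
10 | 3-methylbut-2-enoyl chloride (senecioyl chloride) | CC(C)=CC(=O)Cl | starting material
11 | (R)-1-[2-methoxy-6-(methoxymethoxy)phenyl]-3-methyl-1-oxobutan-2-yl 3-methylbut-2-enoate | COCOc1cccc(OC)c1C(=O)[C@H](OC(=O)C=C(C)C)C(C)C | intermediate
12 | (R)-1-(2-hydroxy-6-methoxyphenyl)-3-methyl-1-oxobutan-2-yl 3-methylbut-2-enoate | COc1cccc(O)c1C(=O)[C@H](OC(=O)C=C(C)C)C(C)C | intermediate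
13 | propiolic acid | C#CC(=O)O | starting material
14 | 3-methoxy-2-[(R)-3-methyl-2-(3-methylbut-2-enoyloxy)butanoyl]phenyl prop-2-ynoate | COc1cccc(OC(=O)C#C)c1C(=O)[C@H](OC(=O)C=C(C)C)C(C)C | intermediate
15 | (R)-1-(7-methoxy-2-oxo-2H-chromen-8-yl)-3-methyl-1-oxobutan-2-yl 3-methylbut-2-enoate (CNP0295407.1) | COc1ccc2ccc(=O)oc2c1C(=O)[C@H](OC(=O)C=C(C)C)C(C)C | target

Total step count: 9
Longest linear sequence: 8 steps (3 → 15, steps 2 to 9)

Steps most likely to fail

Step 9 (key step).
- **Risk:** Attack of ring A on the activated alkyne may be too slow, because an ester oxygen donates less than a free phenol and the C8 ketone withdraws inductively. Addition of trifluoroacetic acid across the alkyne, or acidolysis of the aryl ester, could then overtake cyclisation.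
- **Fallback:** Set out from phenol 12, skip step 8, and reverse the order of bond formation.
  - Phenol 12 and ethyl propiolate with catalytic Pd(OAc)2 in TFA/CH2Cl2 at rt should undergo the known intermolecular hydroarylation of phenols.
  - The much more electron-rich free phenol adds through the same carbon (ortho to OH, para to OMe) in trans fashion and gives ethyl (Z)-cinnamate F1.
  - The cis-placed ester of F1 is captured by the neighbouring hydroxyl in the same acidic medium with loss of ethanol, which comes back to the route at target 15.
  - Addition at the carbon para to the hydroxyl may compete, but that adduct cannot lactonise and should be separable.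

Step 4.
- **Risk:** Addition of the doubly ortho-substituted aryllithium to the crowded amide carbonyl may be sluggish. The aryllithium could then act as a base on the N-methoxy group, or simply survive until the quench.
- **Fallback:** Set out from amide 5 and use a smaller, more reactive electrophile.
  - Reduction of 5 with i-Bu2AlH (THF, −78 °C) should give silyloxy aldehyde F2.
  - F2 is used without delay and treated at −78 °C with aryllithium 6 (made as in step 4), which gives benzylic carbinol F3, expected as a mixture of C1 epimers.
  - Oxidation with Dess–Martin periodinane/NaHCO3 in CH2Cl2 removes the C1 centre and comes back to the route at ketone 8.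

Step 8.
- **Risk:** Conjugate addition of the phenol or of DMAP to the electron-poor alkyne, and oligomerisation of the activated propiolic acid, may compete with O-acylation of the hydrogen-bonded, hindered phenol.
- **Fallback:** Set out from phenol 12 and use an alkyne whose β-carbon is capped.
  - Commercial 3-(trimethylsilyl)propiolic acid with DCC and a full charge of DMAP in CH2Cl2 should give aryl silylpropiolate F4, because the silyl group shields the β-carbon from nucleophiles.
  - Desilylation with TBAF buffered by AcOH (THF, −20 °C) then comes back to the route at aryl propiolate 14.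

Further compounds
F1 | step 9 | ethyl (Z)-3-{2-hydroxy-4-methoxy-3-[(R)-3-methyl-2-(3-methylbut-2-enoyloxy)butanoyl]phenyl}prop-2-enoate | CCOC(=O)/C=C\c1ccc(OC)c(C(=O)[C@H](OC(=O)C=C(C)C)C(C)C)c1O
F2 | step 4 | (R)-2-(tert-butyldimethylsilyloxy)-3-methylbutanal | CC(C)[C@@H](O[Si](C)(C)C(C)(C)C)C=O
F3 | step 4 | (2R)-2-(tert-butyldimethylsilyloxy)-1-[2-methoxy-6-(methoxymethoxy)phenyl]-3-methylbutan-1-ol (C1 epimers) | COCOc1cccc(OC)c1C(O)[C@H](O[Si](C)(C)C(C)(C)C)C(C)C
F4 | step 8 | 3-methoxy-2-[(R)-3-methyl-2-(3-methylbut-2-enoyloxy)butanoyl]phenyl 3-(trimethylsilyl)prop-2-ynoate | COc1cccc(OC(=O)C#C[Si](C)(C)C)c1C(=O)[C@H](OC(=O)C=C(C)C)C(C)C
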